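Start from the easy count: every turnover spends one reagent on one substrate, so the level each curve runs into can be read from the charges, 50.0% of the substrate in blue and 100% in ochre.

- blue: substrate 0.50 M; reagent 0.250 M; time 1.0 h
- ochre: substrate 0.50 M; reagent 0.500 M; time 1.0 h

* part of the substrate that has reacted at the end, blue
* part of the substrate that has reacted at the end, ochre
* what raising the concentration of reagent from its lowest to its highest value here does to the part of the substrate that has reacted (changes below 5 percentage points count as none) (it falls / no change / it rises)

- amounts and yields of by-product count idle adduct too
- run time (blue): 1.0 h

    substrate + reagent + by-product → product + 2 by-product (k1 = 0.076 M⁻² s⁻¹)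
    reagent ⇌ dormant form (K2 = 2.4, k2 = 0.0034 s⁻¹)
    substrate + reagent → product + by-product (k3 = 1.8 × 10⁻⁵ M⁻¹ s⁻¹)
    reagent + by-product ⇌ idle adduct, settled at all times (K4 = 3.8 M⁻¹)

Draw blue first. The opening slope belongs to the seed step, substrate plus reagent unaided, and it is flat: its substrate half-life of 43 h far exceeds the 2.40 min in which reagent relaxes towards dormant form. The by-product-assisted step overtakes the seed step at a by-product fraction of 0.0474% of the substrate charge.

Now the crossing to carry. Balance with dormant form restores free reagent at 0.289 min⁻¹, and the assisted step eats it at a rate that grows with by-product. Set the two equal and you get the handover fraction, free by-product over substrate charge, 25.4%. Beyond it, for a rough tail, let dormant form return by its back run alone, half-life 8.15 min, and count each reagent returned as one turnover.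

Idle adduct makes total by-product 1.21 times the free amount, with reagent taken midway to the knee. So blue's knee stands at 30.6%, reached at 0.981 h. The tail adds 1.28%, giving 31.9%. In ochre the factor is 1.49, the knee comes at 0.498 h and 37.7%, and the tail adds 40.6%, giving 78.3%. So it rises.

The forecast is higher than this reckoning: 37% for blue (32% to 42%) and 84% for ochre (74% to 90%), with the trend it rises. Ochre, it says, “tails off near 84% as reagent and substrate run out together”.

The simulation gives 31.4% in blue and 77.4% in ochre; the trend is it rises, by 46 percentage points.

The forecast stands 5.6 points and 6.6 points high. At the end of blue, free by-product is 29.7% of the substrate charge, past the handover, and dormant form stands at 4.45 times reagent against a balance of 2.4. The gap between the flasks comes from the difference in reagent charge: with blue's reagent in place of its own, ochre reaches 31.4% instead of 77.4%. Take blue with 0.42 M of reagent: the handover fraction holds no reagent term and stays 25.4%, the factor is 1.40, and the knee comes at 0.580 h. The reckoning gives 65.7%; that flask gives 64.9%.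

(The constants used here were set for the occasion.)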